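Amounts first, for whoever takes over this bench: the flask is charged as listed below, and its target is wanted at the three times given.

all flasks: reagent 44.6 mM; impurity 6.7 µM; added ligand 67 µM

| flask | starting material | second substrate | free catalyst | remark | time |
|---|---|---|---|---|---|
| alder | 47 mM | 94 mM | 34 µM | run made earlier |  |
| oak | 47 mM | 94 mM | 53 µM | run made earlier |  |
| elm | 24 mM | 94 mM | 24 µM | run made earlier |  |
| flask | 47 mM | 94.0 mM | 24 µM |  | 15 h |

| run | time / h | target / % | starting material / % |
|---|---|---|---|
| alder | 0.833 | 1.2 | 98.9 |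
| alder | 2.50 | 2.9 | 96.5 |
| alder | 4.00 | 5.1 | 95.4 |
| alder | 6.00 | 7.3 | 92.8 |
| alder | 10.0 | 10.4 | 89.7 |
| alder | 12.0 | 11.5 | 88.2 |
| oak | 0.833 | 2.1 | 98.3 |
| oak | 2.50 | 5.3 | 95.3 |
| oak | 4.00 | 7.4 | 91.9 |
| oak | 6.00 | 10.6 | 89.1 |
| oak | 10.0 | 14.7 | 84.9 |
| oak | 12.0 | 16.6 | 83.6 |
| elm | 2.50 | 2.7 | 97.0 |
| elm | 5.00 | 5.5 | 94.6 |
| elm | 8.00 | 8.6 | 91.7 |
| elm | 10.0 | 10.7 | 89.7 |
| elm | 12.0 | 11.5 | 88.2 |

(each reading ± 0.3 percentage points)

1. amount of target in percent of the starting material charged, at 50 min, 4.0 h and 15 h



In alder at 10.0 h, target and starting material add up to 100%, so I treat the run as plain conversion. Alder reaches 10.4% at 10.0 h and oak reaches 10.6% at 6.00 h, a time ratio of 1.67. That lies nearer to the ratio of catalyst less impurity, 1.70, than to the ratio of raw catalyst, 1.56.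

So I reckon this flask with 17.3 µM of working catalyst, the free catalyst charged less the impurity. With the same starting material as alder, its clock runs at 0.634 of alder's, and 15 h here equals 9.51 h there. Reading alder's curve at the scaled times gives 0.761%, 2.95% and 10.0%, so expect about 90.0% starting material at 15 h.

Don't add free catalyst to this flask: oak shows the clock moving with it. Don't read this flask off elm either, which has the same working catalyst but half the starting material.

The forecast, “follow the alder curve with time scaled”, says 0.7%, 3.2% and 10%, slightly apart from mine at the first two times.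

The flask gives 0.700%, 3.14% and 9.95%, by this scheme:

    second substrate + free catalyst ⇌ catalyst intermediate B (K = 10.0 /M, k = 6400 /M/h)
    2 starting material → self-condensation product (k = 3.20 × 10⁻⁴ /M/h)
    reagent + catalyst intermediate B → free catalyst + second product (k = 39000 /M/h)
    free catalyst + added ligand ⇌ idle complex, settled at all times (K = 8700 /M)
    reagent + catalyst intermediate A → free catalyst + target (k = 720 /M/h)
    starting material + free catalyst ⇌ catalyst intermediate A (K = 420 /M, k = 3800 /M/h)
    free catalyst + impurity → spent catalyst (k = 3.80 × 10⁶ /M/h)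

Spent catalyst stands at 27.9% of the catalyst charged at 15.0 h, with impurity at 0%, and impurity over catalyst charged is 27.9%. Oak has 2.68 times the working catalyst, so this flask's 15 h equals 5.60 h in oak, where its readings at 4.00 h and 6.00 h give 9.97%.

The runs stem from a simulated flask for substances that don't exist.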